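## The problem

Curlignan (22) is a 2-aryl-3-hydroxymethyl-2,3-dihydrobenzofuran: a methyl benzoate ring A is fused through C3a and C7a to a dihydrofuran ring B, which carries a guaiacyl ring C at C2 and a hydroxymethyl group at C3. The two adjacent stereocentres, C2 (S) and C3 (R), hold these substituents trans. Trans is the more stable arrangement, so one centre could in principle correct the other by equilibration, but only through ionisation at C2 (a benzylic ether para to a phenol oxygen) or through ring opening, and both endanger the absolute configuration. A safe plan therefore sets both centres together in one absolute sense and never re-equilibrates them. Three groups limit the reagents: the aryl methyl ester at C5 must survive although the C3 side chain has to reach the alcohol level, the C2–O1 bond is a benzyl aryl ether open to acid and hydrogenolysis, and the free phenol is easily oxidised. Ring A is 1,2,3,5-tetrasubstituted (O1 on C7a, C3 on C3a, ester on C5, methoxy on C7), which is awkward to build regioselectively from a simple benzoate. This same pattern maps onto a 2-pyrone carrying the ester on its C5 and the methoxy on its C3: the pyrone supplies C4–C7, and C3a and C7a are the nucleophilic and the heteroatom-bearing carbon of a ketene acetal, meta and para to the ester, where the polarity of a cycloaddition places them.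

## Retrosynthesis

**22 from 21.** No skeletal bond is cut. The phenol and the primary alcohol are both masked as benzyl ethers in 21 so that one hydrogenolysis ends the synthesis. Benzyl is preferred to silyl because the groups must pass basic peroxide, a hydride reduction, thionation, a lithium amide and prolonged heating. The forward step must remove two O-benzyl groups without opening the benzylic C2–O1 bond.

**21 from 12 and 18.** Ring A is cut at C3a–C4 and C7–C7a. This removes four ring carbons with their ester and methoxy groups as the flat, achiral pyrone 18, and leaves C3a, C7a and all of ring B with both stereocentres in the cyclic ketene O,S-acetal 12. The neighbouring cuts (C2–C3 or O1–C2) keep ring A, so a tetrasubstituted benzoate would have to be made and stereocontrol would move into the ring closure. Here the ring closure creates no lasting stereocentre. The forward reaction must pair the CH carbon of 12 with C6 of 18, lose the lactone bridge by decarboxylation, and aromatise by expelling the sulfur substituent and not the ring oxygen.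

**12 from 11 and 10.** The C–S bond and the enol double bond of 12 go back to thionolactone 11 (S-methylation of its enethiolate), and the thiocarbonyl of 11 to the carbonyl of lactone 10. The O,S-acetal is chosen over an O,O-acetal because the later aromatisation then has one clearly better leaving group. The lactone is simpler still: no sulfur, no enol ether, and a stable trans-4,5-disubstituted γ-butyrolactone. The forward steps must deprotonate only the ring CH2 next to C=S and leave the two stereocentres alone.

**10 from 9, 8 and 6.** These are functional-group changes: benzyl ether 10 from alcohol 9, alcohol from acid 8, acid from acyl oxazolidinone 6. The C3 side chain is brought to the alcohol level here, before ring A and its methyl ester exist, so the two carboxyl carbons never have to be told apart. The reduction must spare the lactone, and the benzylation must avoid alkoxide conditions, under which the hydroxymethyl lactone could translactonise.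

**6 from 3 and 4; 3 from 1 and 2.** The lactone C4–C5 bond (the future C3–C2 bond) and the lactone C–O bond are cut together: an auxiliary-controlled syn aldol between succinate imide 3 and O-benzylvanillin 4, followed by lactonisation. This one event sets both stereocentres, absolute and relative, from a bought auxiliary 1 and acid chloride 2. A syn aldol is required, because ring closure through the syn hydroxyl and ester arm places the acyl and aryl groups trans on the lactone.

**18 from 16, 15, 13 and 14.** The pyrone is opened at its lactone O1–C2 bond to the push–pull diene 16, whose aminomethylidene carbon (pyrone C6) is removed to give the 2-methoxyglutaconate 15. The C3–C4 bond of 15 is cut to methyl methoxyacetate 13 and methyl 3-methoxyacrylate 14, so the methoxy group arrives with 13 and the 5-ester with 14. The forward sequence needs a conjugate addition–elimination, a condensation at the only carbon that can become a methylidene, and an acid lactonisation of the kind that gives coumalates from formylglutaconates.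

## Roads not taken

**Alternative 1:** The cut is C2–C3. A chiral dirhodium tetracarboxylate, Rh2(R-PTAD)4, would decompose the aryldiazoacetate 2,2,2-trichloroethyl 2-diazo-2-{2-[(4-benzyloxy-3-methoxybenzyl)oxy]-3-methoxy-5-(methoxycarbonyl)phenyl}acetate A2. The carbenoid from diazo ester A2 would insert into the benzylic O–CH2 bond five atoms away and give the cis-dihydrobenzofuran diester A1.
- Merits: chirality is catalytic, the ring and both centres form in one step, and the benzylic C–H next to an electron-rich arene is a good insertion site.
- Weak points: A1 is cis, so C3 must be epimerised. A base strong enough to do this can also expel the phenoxide from C2 (retro-oxa-Michael), which would put the C2 configuration at risk. The ether oxygen sits between the methoxy group and the carbenoid carbon, so oxonium ylide formation may compete. A2 needs a tetrasubstituted arylacetic ester that is itself several steps away. The C3 ester must be a trichloroethyl ester so that it can be cleaved and reduced beside the C5 methyl ester.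
- Comparison: after the key step come epimerisation, ester cleavage, reduction and debenzylation. This road is better in using no stoichiometric auxiliary. The chosen plan sets against that a trans product obtained directly and only one carboxyl carbon at the ester level once ring A is present.

**Alternative 2:** The cut is C3–C3a. The substrate would be the enantioenriched flavanone (2S)-2-[4-(benzyloxy)-3-methoxyphenyl]-6-bromo-8-methoxychroman-4-one A4. Flavanone A4 would be treated with PhI(OAc)2 and H2SO4 in HC(OMe)3, which iodinates its enol ether at C3. Ring A of A4 then migrates from the ketal carbon to the iodinated C3, contracting the pyranone to the trans-dihydrobenzofuran-3-carboxylate A3.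
- Merits: a flavanone of the type of A4 is assembled from simple aromatic building blocks, the contraction gives trans directly, and the C3 carbon arrives as an ester in the same step.
- Weak points: the aryl group that must migrate in flavanone A4 is the brominated, less electron-rich ring A, while the guaiacyl ring at C2 is the better migrating and more oxidisable group, so isoflavone-type rearrangement and arene oxidation threaten. C2 of flavanone A4 can racemise through the chalcone in acid. The C5 ester cannot be present during reduction of the C3 ester of A3, so a bromide placeholder and a late methoxycarbonylation of the aryl bromide (CO, MeOH, Pd(OAc)2 with a bisphosphine) are needed.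
- Comparison: on paper the road through A4 and A3 is shorter than the chosen one, and that is a real advantage. The chosen plan sets against it stereocentres that are never exposed to ionising acid and a key step with no competing migration.

**Alternative 3:** The cuts are O1–C2 and C2–C3. Cs2CO3 would expel sulfinate from the phenol sulfone methyl 3-{2-[(tert-butyldimethylsilyl)oxy]-1-(4-methylbenzenesulfonyl)ethyl}-4-hydroxy-5-methoxybenzoate A6 to give an ortho-quinone methide. The ylide from [4-(benzyloxy)-3-methoxybenzyl]dimethylsulfonium tetrafluoroborate A7 would add to the exocyclic carbon, and the phenoxide would displace the sulfide, closing the ring to the trans silyl ether A5.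
- Merits: this is the most convergent road. All oxidation levels are already correct, the closure is trans-selective, and only two deprotections follow.
- Weak points: the absolute configuration would need a chiral sulfide version of A7 or a chiral catalyst, which is not secured for a semi-stabilised benzylic ylide. The quinone methide carries an alkyl substituent with hydrogens that can shift to oxygen to give a styrenyl enol ether. A6 requires ortho-functionalisation of an ester-deactivated phenol.
- Comparison: if enantiocontrol were solved this road would beat the chosen one in step count and convergence. The chosen plan sets against it an absolute and relative configuration fixed by an auxiliary aldol of known sense.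

Key step: step 11

## Route

Remark: the target is read as the (2S,3R) isomer, aryl and hydroxymethyl trans on ring B.
Assumption: compounds 1, 2, 4, 13 and 14 are bought. The double-bond geometry of 16 and 17 and the transient ring-fusion centres of 19 and 20 have no consequence and are left undefined.

Step 1
Reactants: 1 (4S)-4-benzyl-1,3-oxazolidin-2-one; 2 methyl 4-chloro-4-oxobutanoate
Product: 3 methyl 4-[(4S)-4-benzyl-2-oxo-1,3-oxazolidin-3-yl]-4-oxobutanoate
Conditions: n-BuLi, THF, −78 °C; then 2, −78 → 0 °C
Reagents that add atoms: none
Why: N-acylation of the lithiated oxazolidinone; the acid chloride reacts far faster than the methyl ester, so the succinate is differentiated at once.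

Step 2
Reactants: 3 methyl 4-[(4S)-4-benzyl-2-oxo-1,3-oxazolidin-3-yl]-4-oxobutanoate; 4 4-(benzyloxy)-3-methoxybenzaldehyde
Product: 6 (4S)-4-benzyl-3-{[(2S,3S)-2-[4-(benzyloxy)-3-methoxyphenyl]-5-oxooxolan-3-yl]carbonyl}-1,3-oxazolidin-2-one, via syn-aldol hydroxy ester 5 (not isolated)
Conditions: Bu2BOTf, i-Pr2NEt, CH2Cl2, 0 °C; 4, −78 → 0 °C; pH 7 buffer, MeOH, H2O2, 0 °C; then PPTS (cat.), PhMe, 50 °C
Reagents that add atoms: none
Why: Evans syn-aldol: boron enolises only the imide to the Z-enolate, and the chair transition state with the auxiliary benzyl group shielding one face should give the (3S,4S) adduct 5; closure of its syn hydroxyl onto the ester arm then places the acyl and aryl groups trans on lactone 6.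

Step 3
Reactants: 6 (4S)-4-benzyl-3-{[(2S,3S)-2-[4-(benzyloxy)-3-methoxyphenyl]-5-oxooxolan-3-yl]carbonyl}-1,3-oxazolidin-2-one
Product: 8 (2S,3S)-2-[4-(benzyloxy)-3-methoxyphenyl]-5-oxooxolane-3-carboxylic acid, via peroxy acid 7 (not isolated)
Conditions: LiOH, H2O2, THF–H2O, 0 °C; Na2SO3; HCl to pH 2
Reagents that add atoms: hydrogen peroxide (as LiOOH), OO
Why: Hydroperoxide cleavage of an N-acyl oxazolidinone at the exocyclic carbonyl, with sulfite reducing the peroxy acid; any lactone opened by base recloses on acidification, and the trans arrangement is the stable one.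

Step 4
Reactants: 8 (2S,3S)-2-[4-(benzyloxy)-3-methoxyphenyl]-5-oxooxolane-3-carboxylic acid
Product: 9 (4R,5S)-5-[4-(benzyloxy)-3-methoxyphenyl]-4-(hydroxymethyl)oxolan-2-one
Conditions: BH3·THF, THF, 0 °C → rt; MeOH
Reagents that add atoms: none
Why: Borane reduces a carboxylic acid through its acyloxyborane much faster than a lactone, the standard chemoselective reduction of paraconic acids; no stereocentre is touched.

Step 5
Reactants: 9 (4R,5S)-5-[4-(benzyloxy)-3-methoxyphenyl]-4-(hydroxymethyl)oxolan-2-one
Product: 10 (4R,5S)-5-[4-(benzyloxy)-3-methoxyphenyl]-4-[(benzyloxy)methyl]oxolan-2-one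
Conditions: BnOC(=NH)CCl3, TfOH (cat.), CH2Cl2–cyclohexane, 0 °C → rt
Reagents that add atoms: benzyl 2,2,2-trichloroacetimidate, N=C(OCc1ccccc1)C(Cl)(Cl)Cl
Why: Acid-catalysed O-benzylation with a trichloroacetimidate; no alkoxide is formed, so the primary alcohol cannot attack the lactone and translactonise.

Step 6
Reactants: 10 (4R,5S)-5-[4-(benzyloxy)-3-methoxyphenyl]-4-[(benzyloxy)methyl]oxolan-2-one
Product: 11 (4R,5S)-5-[4-(benzyloxy)-3-methoxyphenyl]-4-[(benzyloxy)methyl]oxolane-2-thione
Conditions: Lawesson's reagent (0.6 equiv), PhMe, 90 °C
Reagents that add atoms: Lawesson's reagent, COc1ccc(cc1)P1(=S)SP(=S)(S1)c1ccc(OC)cc1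
Why: Thionation of a γ-lactone carbonyl by the dithiophosphine ylide through a four-membered cycloaddition–cycloreversion; ethers and stereocentres are spectators at this moderate temperature.

Step 7
Reactants: 11 (4R,5S)-5-[4-(benzyloxy)-3-methoxyphenyl]-4-[(benzyloxy)methyl]oxolane-2-thione
Product: 12 (2S,3R)-2-[4-(benzyloxy)-3-methoxyphenyl]-3-[(benzyloxy)methyl]-5-(methylsulfanyl)-2,3-dihydrofuran
Conditions: LiN(i-Pr)2, THF, −78 °C; MeI, −78 → 0 °C
Reagents that add atoms: iodomethane, CI
Why: Deprotonation of the CH2 next to C=S and S-alkylation of the soft enethiolate is the standard entry to cyclic ketene O,S-acetals; the stereocentres are β and γ to the thiocarbonyl and not acidic, and 12 is passed through basic alumina and used at once.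

Step 8
Reactants: 13 methyl methoxyacetate; 14 methyl (E)-3-methoxyprop-2-enoate
Product: 15 dimethyl (E)-4-methoxypent-2-enedioate (racemic)
Conditions: LiN(i-Pr)2 (2.1 equiv), 13 (2.2 equiv), THF, −78 °C; 14, −78 → −20 °C; AcOH
Reagents that add atoms: none
Why: Conjugate addition–elimination (vinylic substitution) of an ester enolate on a β-alkoxyacrylate; the second equivalent of enolate deprotonates the acidic glutaconate and so protects it from further addition, and either double-bond isomer of 15 serves in the next step.

Step 9
Reactants: 15 dimethyl (E)-4-methoxypent-2-enedioate (racemic)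
Product: 16 dimethyl 4-[(dimethylamino)methylidene]-2-methoxypent-2-enedioate (mixture of double-bond isomers)
Conditions: Me2NCH(OMe)2, PhMe, 90 °C
Reagents that add atoms: N,N-dimethylformamide dimethyl acetal, COC(OC)N(C)C
Why: Aminomethylenation of an active methylene compound; the glutaconate anion can condense irreversibly only at the terminus that still bears a hydrogen, which is the carbon next to the future 5-ester.

Step 10
Reactants: 16 dimethyl 4-[(dimethylamino)methylidene]-2-methoxypent-2-enedioate (mixture of double-bond isomers)
Product: 18 methyl 3-methoxy-2-oxo-2H-pyran-5-carboxylate, via hydroxymethylidene diester 17 (not isolated)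
Conditions: AcOH–H2O (9:1), 90 °C
Reagents that add atoms: water, O
Why: Acid hydrolysis of the enamine to enol 17 and lactonisation onto the only ester that gives a six-membered ring, the same closure that turns formylglutaconates into coumalates; the push–pull diene equilibrates its geometry under acid.

Step 11
Reactants: 12 (2S,3R)-2-[4-(benzyloxy)-3-methoxyphenyl]-3-[(benzyloxy)methyl]-5-(methylsulfanyl)-2,3-dihydrofuran; 18 methyl 3-methoxy-2-oxo-2H-pyran-5-carboxylate
Product: 21 methyl (2S,3R)-2-[4-(benzyloxy)-3-methoxyphenyl]-3-[(benzyloxy)methyl]-7-methoxy-2,3-dihydro-1-benzofuran-5-carboxylate, via bridged lactone cycloadduct 19 (not isolated), via 7a-methylsulfanyl cyclohexadiene 20 (not isolated)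
Conditions: 18 (1.5 equiv), PhMe, 110 °C, slow Ar stream
Reagents that add atoms: none
Why: Inverse-electron-demand Diels–Alder reaction of a 2-pyrone with a ketene acetal, followed by cycloreversion and elimination, the established way from coumalate-type pyrones to benzoates. The HOMO of 12 is largest on its C4–H carbon and the LUMO of 18 on C6 (β to the ester, vinylogous to the lactone carbonyl), so the C3a–C4 bond leads and the acetal carbon closes onto the methoxy-bearing pyrone C3 (C7–C7a); this puts C7a para and C3a meta to the ester as required. Ring A is closed as a six-membered carbocycle by an intermolecular, probably asynchronous (4+2) cycloaddition that gives bridged lactone 19; no tether is involved. 19 loses CO2 by retro-(4+2) to diene 20, and 20 aromatises by 1,2-elimination of methanethiol, with the ring oxygen stabilising the developing cation at C7a. No lasting stereocentre is made: the centres at C3a, C4, C7 and C7a are transient, and C2 and C3 lie outside the reacting π-system and are not acidic under neutral heating. The step needs regioselectivity, secured by the matched polarisation above, and loss of thiolate in preference to the ring alkoxide, secured by the weaker C–S bond, the better leaving group MeS− and removal of volatile MeSH in the gas stream. Excess pyrone and exclusion of acid protect the hydrolytically sensitive ketene acetal.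

Step 12
Reactants: 21 methyl (2S,3R)-2-[4-(benzyloxy)-3-methoxyphenyl]-3-[(benzyloxy)methyl]-7-methoxy-2,3-dihydro-1-benzofuran-5-carboxylate
Product: 22 curlignan, methyl (2S,3R)-2-(4-hydroxy-3-methoxyphenyl)-3-(hydroxymethyl)-7-methoxy-2,3-dihydro-1-benzofuran-5-carboxylate
Conditions: H2 (1 atm), Pd/C (10 wt%), EtOAc–MeOH, rt
Reagents that add atoms: none
Why: Hydrogenolysis of an aryl benzyl ether and a primary alkyl benzyl ether; both are unhindered and should cleave before the ring C2–O1 bond, which is a secondary, doubly substituted benzylic ether, provided the reaction is stopped after two equivalents of hydrogen.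

## Compound list

1 | (4S)-4-benzyl-1,3-oxazolidin-2-one | O=C1N[C@@H](Cc2ccccc2)CO1 | starting material
2 | methyl 4-chloro-4-oxobutanoate | COC(=O)CCC(Cl)=O | starting material
3 | methyl 4-[(4S)-4-benzyl-2-oxo-1,3-oxazolidin-3-yl]-4-oxobutanoate | COC(=O)CCC(=O)N1[C@@H](Cc2ccccc2)COC1=O | intermediate
4 | 4-(benzyloxy)-3-methoxybenzaldehyde | COc1cc(C=O)ccc1OCc1ccccc1 | starting material
5 | methyl (3S,4S)-3-{[(4S)-4-benzyl-2-oxo-1,3-oxazolidin-3-yl]carbonyl}-4-[4-(benzyloxy)-3-methoxyphenyl]-4-hydroxybutanoate | COC(=O)C[C@H](C(=O)N1[C@@H](Cc2ccccc2)COC1=O)[C@@H](c1ccc(OCc2ccccc2)c(OC)c1)O | intermediate (not isolated)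
6 | (4S)-4-benzyl-3-{[(2S,3S)-2-[4-(benzyloxy)-3-methoxyphenyl]-5-oxooxolan-3-yl]carbonyl}-1,3-oxazolidin-2-one | O=C1C[C@H](C(=O)N2[C@@H](Cc3ccccc3)COC2=O)[C@@H](c2ccc(OCc3ccccc3)c(OC)c2)O1 | intermediate
7 | (2S,3S)-2-[4-(benzyloxy)-3-methoxyphenyl]-5-oxooxolane-3-carboperoxoic acid | O=C1C[C@H](C(=O)OO)[C@@H](c2ccc(OCc3ccccc3)c(OC)c2)O1 | intermediate (not isolated)
8 | (2S,3S)-2-[4-(benzyloxy)-3-methoxyphenyl]-5-oxooxolane-3-carboxylic acid | O=C1C[C@H](C(=O)O)[C@@H](c2ccc(OCc3ccccc3)c(OC)c2)O1 | intermediate
9 | (4R,5S)-5-[4-(benzyloxy)-3-methoxyphenyl]-4-(hydroxymethyl)oxolan-2-one | O=C1C[C@H](CO)[C@@H](c2ccc(OCc3ccccc3)c(OC)c2)O1 | intermediate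
10 | (4R,5S)-5-[4-(benzyloxy)-3-methoxyphenyl]-4-[(benzyloxy)methyl]oxolan-2-one | O=C1C[C@H](COCc2ccccc2)[C@@H](c2ccc(OCc3ccccc3)c(OC)c2)O1 | intermediate
11 | (4R,5S)-5-[4-(benzyloxy)-3-methoxyphenyl]-4-[(benzyloxy)methyl]oxolane-2-thione | S=C1C[C@H](COCc2ccccc2)[C@@H](c2ccc(OCc3ccccc3)c(OC)c2)O1 | intermediate
12 | (2S,3R)-2-[4-(benzyloxy)-3-methoxyphenyl]-3-[(benzyloxy)methyl]-5-(methylsulfanyl)-2,3-dihydrofuran | CSC1=C[C@H](COCc2ccccc2)[C@@H](c2ccc(OCc3ccccc3)c(OC)c2)O1 | intermediate
13 | methyl methoxyacetate | COCC(=O)OC | starting material
14 | methyl (E)-3-methoxyprop-2-enoate | CO/C=C/C(=O)OC | starting material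
15 | dimethyl (E)-4-methoxypent-2-enedioate (racemic) | COC(=O)/C=C/C(OC)C(=O)OC | intermediate
16 | dimethyl 4-[(dimethylamino)methylidene]-2-methoxypent-2-enedioate (mixture of double-bond isomers) | COC(=O)C(OC)=CC(=CN(C)C)C(=O)OC | intermediate
17 | dimethyl 4-(hydroxymethylidene)-2-methoxypent-2-enedioate (mixture of double-bond isomers) | COC(=O)C(OC)=CC(=CO)C(=O)OC | intermediate (not isolated)
18 | methyl 3-methoxy-2-oxo-2H-pyran-5-carboxylate | COC(=O)C1=COC(=O)C(OC)=C1 | intermediate
19 | methyl (2S,3R)-2-[4-(benzyloxy)-3-methoxyphenyl]-3-[(benzyloxy)methyl]-7-methoxy-7a-(methylsulfanyl)-2,3,3a,4,7,7a-hexahydro-1-benzofuran-5-carboxylate bridged from C4 to C7 by –O–C(=O)– (oxygen on C4, carbonyl carbon on C7; mixture at the four new centres) | COC(=O)C1=CC2(OC)C(=O)OC1C1[C@H](COCc3ccccc3)[C@@H](c3ccc(OCc4ccccc4)c(OC)c3)OC21SC | intermediate (not isolated)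
20 | methyl (2S,3R)-2-[4-(benzyloxy)-3-methoxyphenyl]-3-[(benzyloxy)methyl]-7-methoxy-7a-(methylsulfanyl)-2,3,3a,7a-tetrahydro-1-benzofuran-5-carboxylate (mixture at C3a and C7a) | COC(=O)C1=CC2[C@H](COCc3ccccc3)[C@@H](c3ccc(OCc4ccccc4)c(OC)c3)OC2(SC)C(OC)=C1 | intermediate (not isolated)
21 | methyl (2S,3R)-2-[4-(benzyloxy)-3-methoxyphenyl]-3-[(benzyloxy)methyl]-7-methoxy-2,3-dihydro-1-benzofuran-5-carboxylate | COC(=O)c1cc(OC)c2c(c1)[C@H](COCc1ccccc1)[C@@H](c1ccc(OCc3ccccc3)c(OC)c1)O2 | intermediate
22 | curlignan, methyl (2S,3R)-2-(4-hydroxy-3-methoxyphenyl)-3-(hydroxymethyl)-7-methoxy-2,3-dihydro-1-benzofuran-5-carboxylate | COC(=O)c1cc(OC)c2c(c1)[C@H](CO)[C@@H](c1ccc(O)c(OC)c1)O2 | target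

## Step count and risks

Total: 12 steps. Longest linear sequence: 9 steps (steps 1–7, 11, 12); the pyrone arm (steps 8–10) joins at step 11.

**Step 11 (key step).** The cycloaddition may be slow, because the methoxy group on pyrone C3 raises the diene LUMO and crowds the forming C7–C7a bond. During long heating the ketene acetal may be lost to hydrolysis or to addition of liberated thiol. The sequence may stop after the first C–C bond with opening of the pyrone, or the ring oxygen may be expelled instead of the thiolate during aromatisation.

Fallback, setting out from 12: the diene is exchanged for the more electron-poor and less crowded methyl 3-bromo-2-oxo-2H-pyran-5-carboxylate F1, a known pyrone with the same polarisation. Heating it with 12 in toluene should give, after the same loss of CO2 and MeSH, methyl (2S,3R)-2-[4-(benzyloxy)-3-methoxyphenyl]-3-[(benzyloxy)methyl]-7-bromo-2,3-dihydro-1-benzofuran-5-carboxylate F2. Copper-catalysed methoxylation of the aryl bromide (CuI, NaOMe, MeOH–DMF, 100 °C) then installs the C7 methoxy group, and the route is rejoined at 21.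

**Step 6.** Thionation may stall, or the thionolactone may rearrange to the S-benzylic thiolactone by ionisation of the electron-rich benzylic C–O bond, with loss of configuration at that carbon.

Fallback, setting out from 10: sulfur is avoided altogether. Enolisation with LiN(i-Pr)2 and O-silylation with TBSCl (THF, DMPU, −78 °C) should give the silyl ketene acetal {[(4R,5S)-5-[4-(benzyloxy)-3-methoxyphenyl]-4-[(benzyloxy)methyl]-4,5-dihydrofuran-2-yl]oxy}(tert-butyl)dimethylsilane F3. This is heated directly with 18; decarboxylation and loss of the silanol from the orthoester-type carbon lead to 21, bypassing steps 6 and 7.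

**Step 8.** The enolate may attack the ester carbonyl of 14 (Claisen condensation) or condense with itself, and the β-methoxyacrylate may be too weak an acceptor.

Fallback, setting out from 13: a Lewis-acid route replaces the anionic one. 13 is converted (LiN(i-Pr)2, Me3SiCl, THF, −78 °C) into 1,2-dimethoxy-1-(trimethylsilyloxy)ethene F4. A Mukaiyama aldol of F4 with the acetal methyl 3,3-dimethoxypropanoate F5 (Me3SiOTf cat., CH2Cl2, −78 °C) gives dimethyl 2,3-dimethoxypentanedioate F6. β-Elimination of methanol with DBU returns the route to 15.

**Step 12.** Hydrogenolysis may go on to open the benzylic C2–O1 bond of ring B, or may be stopped early by sulfur residues from step 11 poisoning the catalyst.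

Fallback, setting out from 21: the reductive method is replaced by Lewis-acid debenzylation with BCl3 and pentamethylbenzene as cation scavenger (CH2Cl2, −78 °C). This should cleave both benzyl ethers, spare the methyl ethers and the ester, and lead directly to 22. It makes no new compound (F0).

## Further compounds

F1 | step 11 | methyl 3-bromo-2-oxo-2H-pyran-5-carboxylate | COC(=O)C1=COC(=O)C(Br)=C1
F2 | step 11 | methyl (2S,3R)-2-[4-(benzyloxy)-3-methoxyphenyl]-3-[(benzyloxy)methyl]-7-bromo-2,3-dihydro-1-benzofuran-5-carboxylate | COC(=O)c1cc(Br)c2c(c1)[C@H](COCc1ccccc1)[C@@H](c1ccc(OCc3ccccc3)c(OC)c1)O2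
F3 | step 6 | {[(4R,5S)-5-[4-(benzyloxy)-3-methoxyphenyl]-4-[(benzyloxy)methyl]-4,5-dihydrofuran-2-yl]oxy}(tert-butyl)dimethylsilane | CC(C)(C)[Si](C)(C)OC1=C[C@H](COCc2ccccc2)[C@@H](c2ccc(OCc3ccccc3)c(OC)c2)O1
F4 | step 8 | 1,2-dimethoxy-1-(trimethylsilyloxy)ethene | COC=C(OC)O[Si](C)(C)C
F5 | step 8 | methyl 3,3-dimethoxypropanoate | COC(OC)CC(=O)OC
F6 | step 8 | dimethyl 2,3-dimethoxypentanedioate (mixture of diastereomers) | COC(=O)CC(OC)C(OC)C(=O)OC
F0 | step 12 | none | none
A1 | alternative 1 | 5-methyl 3-(2,2,2-trichloroethyl) (2S,3R)-2-[4-(benzyloxy)-3-methoxyphenyl]-7-methoxy-2,3-dihydro-1-benzofuran-3,5-dicarboxylate (2,3-cis) | COC(=O)c1cc(OC)c2c(c1)[C@@H](C(=O)OCC(Cl)(Cl)Cl)[C@@H](c1ccc(OCc3ccccc3)c(OC)c1)O2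
A2 | alternative 1 | 2,2,2-trichloroethyl 2-diazo-2-{2-[(4-benzyloxy-3-methoxybenzyl)oxy]-3-methoxy-5-(methoxycarbonyl)phenyl}acetate | COC(=O)c1cc(OC)c(OCc2ccc(OCc3ccccc3)c(OC)c2)c(c1)C(=[N+]=[N-])C(=O)OCC(Cl)(Cl)Cl
A3 | alternative 2 | methyl (2S,3S)-2-[4-(benzyloxy)-3-methoxyphenyl]-5-bromo-7-methoxy-2,3-dihydro-1-benzofuran-3-carboxylate (2,3-trans) | Brc1cc(OC)c2c(c1)[C@H](C(=O)OC)[C@@H](c1ccc(OCc3ccccc3)c(OC)c1)O2
A4 | alternative 2 | (2S)-2-[4-(benzyloxy)-3-methoxyphenyl]-6-bromo-8-methoxychroman-4-one | O=C1C[C@@H](c2ccc(OCc3ccccc3)c(OC)c2)Oc2c(OC)cc(Br)cc21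
A5 | alternative 3 | methyl (2S,3R)-2-[4-(benzyloxy)-3-methoxyphenyl]-3-{[(tert-butyldimethylsilyl)oxy]methyl}-7-methoxy-2,3-dihydro-1-benzofuran-5-carboxylate | COC(=O)c1cc(OC)c2c(c1)[C@H](CO[Si](C)(C)C(C)(C)C)[C@@H](c1ccc(OCc3ccccc3)c(OC)c1)O2
A6 | alternative 3 | methyl 3-{2-[(tert-butyldimethylsilyl)oxy]-1-(4-methylbenzenesulfonyl)ethyl}-4-hydroxy-5-methoxybenzoate | COC(=O)c1cc(OC)c(O)c(c1)C(CO[Si](C)(C)C(C)(C)C)S(=O)(=O)c1ccc(C)cc1
A7 | alternative 3 | [4-(benzyloxy)-3-methoxybenzyl]dimethylsulfonium tetrafluoroborate | C[S+](C)Cc1ccc(OCc2ccccc2)c(OC)c1.F[B-](F)(F)F
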